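**Strategy.** The route rests on disconnecting the C4=C5 bond of the only ring, the 3,6-dihydro-1,2-dioxine (O1, O2, C3–C6). That alkene lies between the peroxyketal carbon C3 and the peroxy methine C6, so the peroxide bond O1–O2, already in place, holds the two alkene-bearing halves together. Ring-closing metathesis of an acyclic mixed peroxyketal with a vinyl group on C3 and a propenyl group on C6 closes the ring and fixes the cis alkene in one operation. The precursor comes from an amine-catalysed enantioselective peroxy-Michael addition of a C21 methoxy hydroperoxide to sorbaldehyde, which sets C6. C3 is set last by thermodynamic methanol exchange.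

Key step: step 12

Remark 1: ring atoms are numbered O1, O2, C3 (peroxyketal carbon), C4, C5, C6 (peroxy methine); with this numbering the target is (3R,6R), with OMe cis to the acetate arm.
Remark 2: the facial sense of step 9 is taken from the usual steric model for diarylprolinol silyl ethers (attack anti to the silyloxydiarylmethyl group on the E,s-trans iminium ion), which predicts the (R)-catalyst for the (R)-peroxide; the antipodal catalyst is equally available should the sense prove opposite.

**Step 1**
Reactants: 1 15-pentadecanolide (oxacyclohexadecan-2-one)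
Product: 2 15-hydroxy-N-methoxy-N-methylpentadecanamide
Conditions: MeNHOMe·HCl, AlMe3, CH2Cl2, 0 °C to rt; then cold 1 M HCl
Reagents that add atoms: N,O-dimethylhydroxylamine hydrochloride, CNOC.Cl
Why: Weinreb aminolysis of a lactone: the chloro(methyl)aluminium amide formed in the flask acylates at the lactone carbonyl and the stable aluminium chelate of the amide prevents further reaction, so the sixteen-membered ring opens to the ω-hydroxy amide.

**Step 2**
Reactants: 2 15-hydroxy-N-methoxy-N-methylpentadecanamide
Product: 3 N-methoxy-N-methyl-15-[(1-phenyl-1H-tetrazol-5-yl)sulfanyl]pentadecanamide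
Conditions: 1-phenyl-1H-tetrazole-5-thiol, PPh3, DIAD, THF, 0 °C to rt
Reagents that add atoms: 1-phenyl-1H-tetrazole-5-thiol, Sc1nnnn1-c1ccccc1
Why: Mitsunobu thioetherification: the acidic heteroaryl thiol displaces the activated primary alcohol by SN2 and the amide is untouched.

**Step 3**
Reactants: 3 N-methoxy-N-methyl-15-[(1-phenyl-1H-tetrazol-5-yl)sulfanyl]pentadecanamide
Product: 4 N-methoxy-N-methyl-15-[(1-phenyl-1H-tetrazol-5-yl)sulfonyl]pentadecanamide
Conditions: (NH4)6Mo7O24·4H2O (cat.), 30% H2O2, EtOH, 0 °C to rt
Reagents that add atoms: hydrogen peroxide, OO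
Why: Molybdate-catalysed sulfide-to-sulfone oxidation: the peroxomolybdate oxidises sulfur twice, and the amide with its N–O bond is inert to this oxidant.

**Step 4**
Reactants: 4 N-methoxy-N-methyl-15-[(1-phenyl-1H-tetrazol-5-yl)sulfonyl]pentadecanamide; 5 (E)-crotonaldehyde
Product: 6 (15E,17E)-N-methoxy-N-methylnonadeca-15,17-dienamide
Conditions: KN(SiMe3)2, DME, −60 °C; then 5, −60 °C to rt
Reagents that add atoms: none
Why: Julia–Kocienski olefination: the sulfone α-CH2 is the most acidic site, its potassium carbanion adds to the aldehyde and Smiles rearrangement with loss of SO2 and the tetrazolone forms C15=C16 with the E preference typical of phenyltetrazolyl sulfones in DME, while the E bond of 5 is carried over unchanged (a minor 15Z isomer would be equilibrated with catalytic I2).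

**Step 5**
Reactants: 6 (15E,17E)-N-methoxy-N-methylnonadeca-15,17-dienamide; 7 vinylmagnesium bromide
Product: 8 (17E,19E)-henicosa-1,17,19-trien-3-one
Conditions: THF, −20 to 0 °C; inverse quench into cold aq. NaHSO4; crude used at once
Reagents that add atoms: none
Why: Weinreb ketone synthesis: the magnesium chelate of the tetrahedral adduct survives until the quench, so only one vinyl group adds, and the cold acidic inverse quench keeps the released amine protonated so that it cannot add to the new enone.

**Step 6**
Reactants: 8 (17E,19E)-henicosa-1,17,19-trien-3-one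
Product: 10 [(17E,19E)-3,3-dimethoxyhenicosa-17,19-dien-1-yl](phenyl)selane, via selanyl ketone 9 (not isolated)
Conditions: PhSeH, CH2Cl2, 0 °C (argon, dark); then CH(OMe)3, MeOH, CSA (cat.), rt; Et3N quench
Reagents that add atoms: benzeneselenol, [SeH]c1ccccc1; trimethyl orthoformate, COC(OC)OC
Why: Conjugate addition of a selenol followed by acid-catalysed ketalisation: the soft selenol adds quickly to the vinyl ketone and removes the enone, after which the saturated ketone forms its dimethyl ketal with orthoformate as water scavenger, which the enone itself could not do without adding methanol across the double bond.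

**Step 7**
Reactants: 10 [(17E,19E)-3,3-dimethoxyhenicosa-17,19-dien-1-yl](phenyl)selane
Product: 12 (17E,19E)-3,3-dimethoxyhenicosa-1,17,19-triene, via selenoxide 11 (not isolated)
Conditions: NaIO4, NaHCO3, THF/MeOH/H2O, 0 °C to rt; then i-Pr2NH, PhMe, 60 °C
Reagents that add atoms: none
Why: Selenoxide syn-elimination: periodate oxidises only selenium, the selenoxide has β-hydrogens only on C2 and so can give only the vinyl group, the bicarbonate protects the acid-labile allylic ketal and the amine traps PhSeOH before it can add to an alkene.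

**Step 8**
Reactants: 12 (17E,19E)-3,3-dimethoxyhenicosa-1,17,19-triene
Product: 13 (17E,19E)-3-hydroperoxy-3-methoxyhenicosa-1,17,19-triene (racemic)
Conditions: anhydrous H2O2 in Et2O (dried over MgSO4, about 5 equiv), CSA (cat.), 0 °C; NaHCO3 quench
Reagents that add atoms: hydrogen peroxide, OO
Why: Acid-catalysed perhydrolysis (transketalisation) of a ketal: loss of methanol gives the methoxy-stabilised cation, which the α-effect nucleophile H2O2 in excess captures at the ketal carbon, and the reaction should stop after one exchange because the product re-ionises more easily by loss of H2O2 than by loss of methanol to a hydroperoxy carbenium ion; the new centre is racemic.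

**Step 9**
Reactants: 13 (17E,19E)-3-hydroperoxy-3-methoxyhenicosa-1,17,19-triene; 14 (2E,4E)-hexa-2,4-dienal (sorbaldehyde)
Product: 15 (3R,4E)-3-{[(17E,19E)-3-methoxyhenicosa-1,17,19-trien-3-yl]peroxy}hex-4-enal (both epimers at the ketal carbon)
Conditions: (R)-2-[diphenyl(trimethylsilyloxy)methyl]pyrrolidine (20 mol%), PhCO2H (20 mol%), 14 (3 equiv), toluene, 0 °C
Reagents that add atoms: none
Why: Iminium-catalysed asymmetric peroxy-Michael (oxa-Michael) addition: the hydroperoxide adds to the β-carbon of the E,s-trans iminium ion of 14, where the LUMO coefficient is largest for a hard oxygen nucleophile, from the face left open by the silyloxydiphenylmethyl group, which sets the future ring carbon C6 as (R); the ketal carbon of 13 is not controlled, so 15 is a pair of epimers at that carbon only.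

**Step 10**
Reactants: 15 (3R,4E)-3-{[(17E,19E)-3-methoxyhenicosa-1,17,19-trien-3-yl]peroxy}hex-4-enal
Product: 16 (3R,4E)-3-{[(17E,19E)-3-methoxyhenicosa-1,17,19-trien-3-yl]peroxy}hex-4-enoic acid
Conditions: NaClO2, NaH2PO4, 2-methyl-2-butene (excess), t-BuOH/H2O, 0 °C, short reaction time
Reagents that add atoms: sodium chlorite, [Na+].[O-]Cl=O
Why: Pinnick (chlorite) oxidation: HClO2 adds to the aldehyde and fragments to the acid under weakly acidic, base-free conditions, so the β-peroxy carbonyl compound cannot undergo retro-Michael loss or Kornblum–DeLaMare cleavage, the alkene scavenger removes HOCl, and the short cold contact with the buffer should spare the mixed peroxyketal.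

**Step 11**
Reactants: 16 (3R,4E)-3-{[(17E,19E)-3-methoxyhenicosa-1,17,19-trien-3-yl]peroxy}hex-4-enoic acid
Product: 17 methyl (3R,4E)-3-{[(17E,19E)-3-methoxyhenicosa-1,17,19-trien-3-yl]peroxy}hex-4-enoate
Conditions: TMSCHN2, PhMe/MeOH (4:1), 0 °C
Reagents that add atoms: trimethylsilyldiazomethane, C[Si](C)(C)C=[N+]=[N-]
Why: Methyl esterification with a diazoalkane: the acid protonates the diazo carbon, methanol removes silicon and the carboxylate is methylated with loss of N2 under neutral conditions that leave the peroxide and the ketal alone.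

**Step 12**
Reactants: 17 methyl (3R,4E)-3-{[(17E,19E)-3-methoxyhenicosa-1,17,19-trien-3-yl]peroxy}hex-4-enoate
Product: 18 methyl 2-[(6R)-3-methoxy-3-[(14E,16E)-octadeca-14,16-dien-1-yl]-3,6-dihydro-1,2-dioxin-6-yl]acetate (both C3 epimers)
Conditions: second-generation Hoveyda–Grubbs catalyst RuCl2(H2IMes)(=CH-C6H4-2-O-i-Pr) (H2IMes = 1,3-dimesitylimidazolidin-2-ylidene; 5 mol%), CH2Cl2 (0.005 M), 40 °C, argon sparge; ethyl vinyl ether quench as soon as 17 is consumed
Reagents that add atoms: none
Why: Ring-closing olefin metathesis: the ruthenium alkylidene exchanges onto the less hindered C6 propenyl group, adds [2+2] to the C3 vinyl group four atoms away, and cycloreversion of the ruthenacyclobutane releases the ring, the methylidene left on ruthenium re-entering at the next propenyl group with loss of propene, which the argon stream removes. The closest known reaction type is ring-closing metathesis of unsaturated dialkyl peroxides and peroxyketals to cyclic peroxides. The six-membered 3,6-dihydro-1,2-dioxine closes as a 1,7-diene cyclisation across the C3–O2–O1–C6 tether, and a ring of this size can hold the new C4=C5 bond only cis. No stereocentre is created: C6 stays (R) because no bond to it is broken, and C3 stays a mixture. The step needs chemoselectivity for the two peroxide-bound alkenes over the side-chain diene and over the O–O bond; the first rests on fast intramolecular closure at high dilution against slow bimolecular reaction at a remote internal conjugated diene, the second on neutral, base-free and phosphine-free conditions that leave the peroxide, the C6–H next to it and the ketal alone.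

**Step 13**
Reactants: 18 methyl 2-[(6R)-3-methoxy-3-[(14E,16E)-octadeca-14,16-dien-1-yl]-3,6-dihydro-1,2-dioxin-6-yl]acetate (both C3 epimers)
Product: 19 xestin A, methyl 2-[(3R,6R)-3-methoxy-3-[(14E,16E)-octadeca-14,16-dien-1-yl]-3,6-dihydro-1,2-dioxin-6-yl]acetate
Conditions: CSA (5 mol%), anhydrous MeOH, 0 °C to rt; Et3N quench; chromatography, minor epimer returned to the same conditions
Reagents that add atoms: methanol, CO
Why: Acid-catalysed transketalisation under thermodynamic control: reversible loss of methanol gives the ring peroxycarbenium ion conjugated with C4=C5, which takes methanol back from either face until equilibrium, and the favoured half-chair should carry OMe pseudoaxial (anomeric effect with O2) with the C18 chain and the C6 acetate arm both pseudoequatorial, which is the (3R,6R) epimer; C6 is not touched by acid and the methyl ester exchanges only with itself.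

**Compound list**
1 | 15-pentadecanolide (oxacyclohexadecan-2-one) | O=C1CCCCCCCCCCCCCCO1 | starting material
2 | 15-hydroxy-N-methoxy-N-methylpentadecanamide | CON(C)C(=O)CCCCCCCCCCCCCCO | intermediate
3 | N-methoxy-N-methyl-15-[(1-phenyl-1H-tetrazol-5-yl)sulfanyl]pentadecanamide | CON(C)C(=O)CCCCCCCCCCCCCCSc1nnnn1-c1ccccc1 | intermediate
4 | N-methoxy-N-methyl-15-[(1-phenyl-1H-tetrazol-5-yl)sulfonyl]pentadecanamide | CON(C)C(=O)CCCCCCCCCCCCCCS(=O)(=O)c1nnnn1-c1ccccc1 | intermediate
5 | (E)-crotonaldehyde | C/C=C/C=O | starting material
6 | (15E,17E)-N-methoxy-N-methylnonadeca-15,17-dienamide | C/C=C/C=C/CCCCCCCCCCCCCC(=O)N(C)OC | intermediate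
7 | vinylmagnesium bromide | C=C[Mg]Br | starting material
8 | (17E,19E)-henicosa-1,17,19-trien-3-one | C/C=C/C=C/CCCCCCCCCCCCCC(=O)C=C | intermediate
9 | (17E,19E)-1-(phenylselanyl)henicosa-17,19-dien-3-one | C/C=C/C=C/CCCCCCCCCCCCCC(=O)CC[Se]c1ccccc1 | intermediate
10 | [(17E,19E)-3,3-dimethoxyhenicosa-17,19-dien-1-yl](phenyl)selane | C/C=C/C=C/CCCCCCCCCCCCCC(OC)(OC)CC[Se]c1ccccc1 | intermediate
11 | (17E,19E)-3,3-dimethoxy-1-(phenylseleninyl)henicosa-17,19-diene | C/C=C/C=C/CCCCCCCCCCCCCC(OC)(OC)CC[Se](=O)c1ccccc1 | intermediate
12 | (17E,19E)-3,3-dimethoxyhenicosa-1,17,19-triene | C/C=C/C=C/CCCCCCCCCCCCCC(OC)(OC)C=C | intermediate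
13 | (17E,19E)-3-hydroperoxy-3-methoxyhenicosa-1,17,19-triene, racemic | C/C=C/C=C/CCCCCCCCCCCCCC(OC)(OO)C=C | intermediate
14 | (2E,4E)-hexa-2,4-dienal (sorbaldehyde) | C/C=C/C=C/C=O | starting material
15 | (3R,4E)-3-{[(17E,19E)-3-methoxyhenicosa-1,17,19-trien-3-yl]peroxy}hex-4-enal, epimers at the ketal carbon | C/C=C/[C@@H](CC=O)OOC(OC)(C=C)CCCCCCCCCCCCC/C=C/C=C/C | intermediate
16 | (3R,4E)-3-{[(17E,19E)-3-methoxyhenicosa-1,17,19-trien-3-yl]peroxy}hex-4-enoic acid | C/C=C/[C@@H](CC(=O)O)OOC(OC)(C=C)CCCCCCCCCCCCC/C=C/C=C/C | intermediate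
17 | methyl (3R,4E)-3-{[(17E,19E)-3-methoxyhenicosa-1,17,19-trien-3-yl]peroxy}hex-4-enoate | C/C=C/[C@@H](CC(=O)OC)OOC(OC)(C=C)CCCCCCCCCCCCC/C=C/C=C/C | intermediate
18 | methyl 2-[(6R)-3-methoxy-3-[(14E,16E)-octadeca-14,16-dien-1-yl]-3,6-dihydro-1,2-dioxin-6-yl]acetate, both C3 epimers | C/C=C/C=C/CCCCCCCCCCCCCC1(OC)C=C[C@@H](CC(=O)OC)OO1 | intermediate
19 | xestin A, methyl 2-[(3R,6R)-3-methoxy-3-[(14E,16E)-octadeca-14,16-dien-1-yl]-3,6-dihydro-1,2-dioxin-6-yl]acetate | C/C=C/C=C/CCCCCCCCCCCCC[C@]1(OC)C=C[C@@H](CC(=O)OC)OO1 | target

**Count.** Total steps: 13. Longest linear sequence: 13 steps, from 1 to 19.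

**Steps most likely to fail**

Step 9. What may go wrong: the hindered tertiary hydroperoxide may add slowly, so that retro-addition, closure of the enamine to a 2,3-epoxy aldehyde with loss of the hemiketal alkoxide, or 1,6-addition to the dienal erode yield and enantiomeric purity. The fallback separates the two C–O bond formations; it sets out from 14 and 12 and comes back at 17. 2-Methoxypropan-2-yl hydroperoxide F1 (from 2-methoxypropene and H2O2), a small hydroperoxide of the kind established for amine-catalysed peroxidation, is added to 14 with the same catalyst to give (3R,4E)-3-[(2-methoxypropan-2-yl)peroxy]hex-4-enal F2. Chlorite oxidation gives (3R,4E)-3-[(2-methoxypropan-2-yl)peroxy]hex-4-enoic acid F3, and TMSCHN2 gives methyl (3R,4E)-3-[(2-methoxypropan-2-yl)peroxy]hex-4-enoate F4. Aqueous AcOH in THF removes the ketal to give methyl (3R,4E)-3-hydroperoxyhex-4-enoate F5. Acid-catalysed transketalisation of 12 with F5 (CSA cat., CH2Cl2, 4 Å sieves, 0 °C) then gives 17, so hydroperoxide 13 is not needed.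

Step 8. What may go wrong: the 1-methoxyallyl cation may be captured at its terminal carbon (allylic transposition, net conjugate addition), adventitious water may hydrolyse it to the enone, or a second exchange may give the geminal dihydroperoxide. The fallback carries out the exchange before the vinyl group exists; it sets out from 10 and comes back at 13. Ketal 10 is treated with excess ethereal H2O2 and CSA (slightly more than 1 equiv, because the selenoxide is basic) at 0 °C. The peroxide oxidises selenium at once, and the saturated ketal, which cannot form an allyl cation, exchanges one methoxy group to give (17E,19E)-3-hydroperoxy-3-methoxy-1-(phenylseleninyl)henicosa-17,19-diene F6. After H2O2 is washed out, warming with i-Pr2NH in toluene (40–60 °C) eliminates PhSeOH and gives 13.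

Step 12. What may go wrong: the ruthenium carbene may engage the side-chain diene (truncation, oligomers, E/Z scrambling), closure at the vinyl group on the fully substituted C3 may be slow, or ruthenium may cleave the O–O bond. The fallback closes the ring through the O2–C3 bond (peroxy-hemiketalisation of a γ-hydroperoxy Z-enone) with no metathesis; it sets out from 6 and 14 and comes back at 18. Amide 6 acylates Ph3P=CH2 (2 equiv, THF) to give the stabilised ylide (16E,18E)-1-(triphenyl-λ5-phosphanylidene)icosa-16,18-dien-2-one F7. Aldehyde 14 is taken to ester F4 exactly as in the fallback for step 9, and ozonolysis of its only alkene (O3, CH2Cl2, −78 °C; Me2S) gives methyl (3R)-3-[(2-methoxypropan-2-yl)peroxy]-4-oxobutanoate F8. Base-free Wittig reaction of F8 with F7 (CH2Cl2, rt) gives methyl (3R,4E,20E,22E)-3-[(2-methoxypropan-2-yl)peroxy]-6-oxotetracosa-4,20,22-trienoate F9. Aqueous AcOH frees methyl (3R,4E,20E,22E)-3-hydroperoxy-6-oxotetracosa-4,20,22-trienoate F10. Irradiation at 366 nm in degassed benzene, where the side-chain diene does not absorb, should isomerise the enone to Z, which closes to the cyclic hemiperoxyketal methyl 2-[(6R)-3-hydroxy-3-[(14E,16E)-octadeca-14,16-dien-1-yl]-3,6-dihydro-1,2-dioxin-6-yl]acetate F11. CSA in MeOH converts F11 into 18, which enters step 13.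

**Further compounds**
F1 | step 9 | 2-methoxypropan-2-yl hydroperoxide | COC(C)(C)OO
F2 | step 9 | (3R,4E)-3-[(2-methoxypropan-2-yl)peroxy]hex-4-enal | C/C=C/[C@@H](CC=O)OOC(C)(C)OC
F3 | step 9 | (3R,4E)-3-[(2-methoxypropan-2-yl)peroxy]hex-4-enoic acid | C/C=C/[C@@H](CC(=O)O)OOC(C)(C)OC
F4 | step 9 | methyl (3R,4E)-3-[(2-methoxypropan-2-yl)peroxy]hex-4-enoate | C/C=C/[C@@H](CC(=O)OC)OOC(C)(C)OC
F5 | step 9 | methyl (3R,4E)-3-hydroperoxyhex-4-enoate | C/C=C/[C@@H](CC(=O)OC)OO
F6 | step 8 | (17E,19E)-3-hydroperoxy-3-methoxy-1-(phenylseleninyl)henicosa-17,19-diene | C/C=C/C=C/CCCCCCCCCCCCCC(OC)(OO)CC[Se](=O)c1ccccc1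
F7 | step 12 | (16E,18E)-1-(triphenyl-λ5-phosphanylidene)icosa-16,18-dien-2-one | C/C=C/C=C/CCCCCCCCCCCCCC(=O)C=P(c1ccccc1)(c1ccccc1)c1ccccc1
F8 | step 12 | methyl (3R)-3-[(2-methoxypropan-2-yl)peroxy]-4-oxobutanoate | O=C[C@@H](CC(=O)OC)OOC(C)(C)OC
F9 | step 12 | methyl (3R,4E,20E,22E)-3-[(2-methoxypropan-2-yl)peroxy]-6-oxotetracosa-4,20,22-trienoate | C/C=C/C=C/CCCCCCCCCCCCCC(=O)/C=C/[C@@H](CC(=O)OC)OOC(C)(C)OC
F10 | step 12 | methyl (3R,4E,20E,22E)-3-hydroperoxy-6-oxotetracosa-4,20,22-trienoate | C/C=C/C=C/CCCCCCCCCCCCCC(=O)/C=C/[C@@H](CC(=O)OC)OO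
F11 | step 12 | methyl 2-[(6R)-3-hydroxy-3-[(14E,16E)-octadeca-14,16-dien-1-yl]-3,6-dihydro-1,2-dioxin-6-yl]acetate | C/C=C/C=C/CCCCCCCCCCCCCC1(O)C=C[C@@H](CC(=O)OC)OO1
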